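**Strategy.** The route rests on disconnecting ring B at C9–C10 and at the C8–O bond, as in the protonation-initiated cyclase step that ends with oxygen capture of the C8 cation. The precursor is a ring A cyclohexene (C1=C10 olefin; C4 and C5 set by an enantioselective Diels–Alder reaction) carrying an (E)-C8=C9 olefin and a C13 methyl ketone. In one operation acid generates the C10 cation, the olefin closes ring B, and the ketone oxygen traps C8 as a temporary pyran ring, later hydrolysed. The step exploits the ring B array of quaternary C10, C9 and the equatorial C8 carbinol trans to the C9 side chain, all three set together. Labdane numbering is used.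

Key step: step 6

Assumption: the (S)-configured oxazaborolidinium ion is taken to shield the enal face that leads to the (1S,2R) adduct 6; if its sense of induction is the opposite, the mirror-image (R)-catalyst is used with no other change.

**Step 1**
Reactants: 1 (E)-geranylacetone
Product: 3 (2E,6E)-2,6-dimethyl-10-oxoundeca-2,6-dienal, via allylic alcohol 2 (not isolated)
Conditions: SeO2 (0.3 equiv), t-BuOOH, salicylic acid (cat.), CH2Cl2, 23 °C; then MnO2, CH2Cl2, 23 °C
Reagents that add atoms: selenium dioxide O=[Se]=O (delivers the oxygen atom), tert-butyl hydroperoxide CC(C)(C)OO (re-oxidant and ultimate oxygen source)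
Why: Allylic oxidation (ene reaction, then [2,3]-sigmatropic shift) should attack the (E)-methyl group of the terminal trisubstituted olefin and leave the ketone untouched at room temperature, and MnO2 then converges the alcohol/aldehyde mixture to the (E)-enal.

**Step 2**
Reactants: 3 (2E,6E)-2,6-dimethyl-10-oxoundeca-2,6-dienal
Product: 4 (5E,9E)-6,10-dimethyldodeca-5,9,11-trien-2-one
Conditions: Ph3PCH3Br, n-BuLi, THF, 0 °C; then 3 (ylide 1.05 equiv), −78 → 0 °C
Reagents that add atoms: methyltriphenylphosphonium bromide C[P+](c1ccccc1)(c1ccccc1)c1ccccc1.[Br-]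
Why: Wittig methylenation, in which the unstabilised ylide should react with the aldehyde much faster than with the methyl ketone at low temperature, leaving the (E)-trisubstituted olefin of the new 1,3-diene unchanged.

**Step 3**
Reactants: 4 (5E,9E)-6,10-dimethyldodeca-5,9,11-trien-2-one; 5 methacrolein
Product: 6 (1S,2R)-1,3-dimethyl-2-[(3E)-3-methyl-7-oxooct-3-en-1-yl]cyclohex-3-ene-1-carbaldehyde
Conditions: 5 (3 equiv), (S)-oxazaborolidinium triflimide made from (S)-α,α-diphenylprolinol, tri-o-tolylboroxine and HNTf2 (20 mol %), CH2Cl2, −78 → −40 °C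
Reagents that add atoms: none
Why: Catalytic enantioselective Diels–Alder reaction in which the CH2 terminus of boron-bound methacrolein should bond to the unsubstituted diene terminus C2 (ortho orientation from the C5 substituent, less hindered and through the more substituted allyl-cation-like transition state), the formyl group endo places CHO cis to the C5 chain, and the catalyst shields one enal face so that C4 and C5 are set together.

**Step 4**
Reactants: 6 (1S,2R)-1,3-dimethyl-2-[(3E)-3-methyl-7-oxooct-3-en-1-yl]cyclohex-3-ene-1-carbaldehyde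
Product: 7 (5E)-8-[(1R,6S)-6-(hydroxymethyl)-2,6-dimethylcyclohex-2-en-1-yl]-6-methyloct-5-en-2-one
Conditions: NaBH(OAc)3 (from NaBH4 and AcOH), toluene, 60 °C
Reagents that add atoms: none
Why: Chemoselective hydride reduction, since the electron-poor triacetoxyborohydride reduces aldehydes but not ketones, and the aldehyde has no α-hydrogen so no stereocentre is at risk.

**Step 5**
Reactants: 7 (5E)-8-[(1R,6S)-6-(hydroxymethyl)-2,6-dimethylcyclohex-2-en-1-yl]-6-methyloct-5-en-2-one
Product: 8 [(1S,2R)-1,3-dimethyl-2-[(3E)-3-methyl-7-oxooct-3-en-1-yl]cyclohex-3-en-1-yl]methyl 2,2-dimethylpropanoate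
Conditions: PivCl, pyridine, DMAP (cat.), CH2Cl2, 0 → 23 °C
Reagents that add atoms: pivaloyl chloride CC(C)(C)C(Cl)=O
Why: Acylation of the primary alcohol gives an ester whose oxygen is too weakly nucleophilic to capture the C10 cation in step 6 and which has no α-hydrogen, so it should survive the amide base of step 8.

**Step 6**
Reactants: 8 [(1S,2R)-1,3-dimethyl-2-[(3E)-3-methyl-7-oxooct-3-en-1-yl]cyclohex-3-en-1-yl]methyl 2,2-dimethylpropanoate
Product: 10 8α-hydroxy-19-pivaloyloxy-14,15-dinorlabdan-13-one, via tricyclic enol ether 9 (not isolated)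
Conditions: ClSO3H (3 equiv), 2-nitropropane, −78 °C; ice-water quench; then 1 M aq. HCl, THF, 23 °C
Reagents that add atoms: water O
Why: Markovnikov protonation of the C1=C10 ring olefin gives the tertiary C10 cation, C9 of the (E)-C8=C9 olefin attacks it, and the tertiary C8 cation is captured by the ketone oxygen as a six-membered oxocarbenium ion that gives enol ether 9 on quench; dilute aqueous acid then hydrolyses 9, so the former ketone oxygen remains as the C8 hydroxyl. The closest known reaction type is the superacid-promoted biomimetic cation–olefin cyclisation of monocyclic homofarnesic acid or of farnesylacetone with internal oxygen termination. Ring B closes in a 6-endo-trig mode (with respect to the C8=C9 olefin) through a chair transition state, and the temporary pyran ring closes by carbonyl-oxygen attack on the C8 cation. C10 is controlled by the existing C5 centre (C9 bonds on the face syn to H-5 with the C5 chain equatorial, giving the trans-decalin with a β-methyl), while C9 and C8 are controlled by the olefin geometry (anti addition across the E olefin puts C11 and the oxygen both equatorial and the C8 methyl axial). The step needs protonation of the ring olefin rather than the chain olefin and no capture or proton loss at C10: the protonated ketone deactivates the nearby chain olefin by its charge, the C19 ester carbonyl could reach C10 only through a seven-membered ring, and the non-basic medium at −78 °C disfavours loss of H-5.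

**Step 7**
Reactants: 10 8α-hydroxy-19-pivaloyloxy-14,15-dinorlabdan-13-one
Product: 11 19-pivaloyloxy-8α-(trimethylsilyloxy)-14,15-dinorlabdan-13-one
Conditions: 1-(trimethylsilyl)imidazole, CH2Cl2, 23 °C
Reagents that add atoms: 1-(trimethylsilyl)imidazole C[Si](C)(C)n1ccnc1
Why: Silylation of the hindered tertiary hydroxyl with a neutral, reactive silyl donor that should neither enolise nor silylate the ketone.

**Step 8**
Reactants: 11 19-pivaloyloxy-8α-(trimethylsilyloxy)-14,15-dinorlabdan-13-one
Product: 13 19-pivaloyloxy-8α-(trimethylsilyloxy)-14,15-dinorlabd-13(16)-en-13-yl trifluoromethanesulfonate, via lithium enolate 12 (not isolated)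
Conditions: lithium diisopropylamide (1.15 equiv), THF, −78 °C; then N-(5-chloropyridin-2-yl)bis(trifluoromethanesulfonyl)imide, −78 → 0 °C
Reagents that add atoms: N-(5-chloropyridin-2-yl)bis(trifluoromethanesulfonyl)imide Clc1ccc(N(S(=O)(=O)C(F)(F)F)S(=O)(=O)C(F)(F)F)nc1
Why: Kinetic deprotonation by the hindered amide base should occur at the C16 methyl rather than the C12 methylene, and O-triflation of enolate 12 fixes that regiochemistry, while the silyl ether prevents alkoxide formation and hemiketalisation.

**Step 9**
Reactants: 13 19-pivaloyloxy-8α-(trimethylsilyloxy)-14,15-dinorlabd-13(16)-en-13-yl trifluoromethanesulfonate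
Product: 14 19-pivaloyloxy-8α-(trimethylsilyloxy)labda-13(16),14-diene
Conditions: Bu3SnCH=CH2, Pd(PPh3)4 (5 mol %), LiCl, THF, 65 °C
Reagents that add atoms: tributyl(vinyl)stannane C=C[Sn](CCCC)(CCCC)CCCC
Why: Stille coupling (oxidative addition of zerovalent palladium into the vinyl C–OTf bond, transmetalation, reductive elimination) should give the 2-substituted 1,3-diene with the methylene fixed at C13=C16.

**Step 10**
Reactants: 14 19-pivaloyloxy-8α-(trimethylsilyloxy)labda-13(16),14-diene
Product: 16 labda-13(16),14-diene-8α,19-diol, via silyl ether alcohol 15 (not isolated)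
Conditions: diisobutylaluminium hydride (3 equiv), CH2Cl2, −78 °C, potassium sodium tartrate work-up; then 1 M aq. HCl, THF, 0 °C
Reagents that add atoms: none
Why: Hydride reduction should cleave the pivalate while the diene and silyl ether are inert, and brief dilute acid then removes the tertiary trimethylsilyl group without ionising the tertiary alcohol.

**Step 11**
Reactants: 16 labda-13(16),14-diene-8α,19-diol; 17 Meldrum's acid (2,2-dimethyl-1,3-dioxane-4,6-dione); 18 vanillin
Product: 21 8α-hydroxylabda-13(16),14-dien-19-yl (E)-ferulate, via malonate half-ester 19 (not isolated), via arylidene malonate 20 (not isolated)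
Conditions: 17 (1.05 equiv), toluene, 100 °C; then 18 (1.5 equiv), pyridine, piperidine (cat.), 60 °C
Reagents that add atoms: none
Why: Ring-opening acylation of the primary C19 hydroxyl by Meldrum's acid leaves the hindered tertiary C8 hydroxyl free, and Knoevenagel–Doebner condensation of 19 with vanillin followed by decarboxylation of 20 should give the (E)-cinnamate with its free phenol, the E geometry being the thermodynamic outcome of the decarboxylative elimination.

**Compound list**
1 | (E)-geranylacetone, (5E)-6,10-dimethylundeca-5,9-dien-2-one | CC(=O)CC/C=C(\C)CCC=C(C)C | starting material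
2 | (5E,9E)-11-hydroxy-6,10-dimethylundeca-5,9-dien-2-one | CC(=O)CC/C=C(\C)CC/C=C(\C)CO | intermediate (not isolated)
3 | (2E,6E)-2,6-dimethyl-10-oxoundeca-2,6-dienal | CC(=O)CC/C=C(\C)CC/C=C(\C)C=O | intermediate
4 | (5E,9E)-6,10-dimethyldodeca-5,9,11-trien-2-one | CC(=O)CC/C=C(\C)CC/C=C(\C)C=C | intermediate
5 | methacrolein, 2-methylprop-2-enal | CC(=C)C=O | starting material
6 | (1S,2R)-1,3-dimethyl-2-[(3E)-3-methyl-7-oxooct-3-en-1-yl]cyclohex-3-ene-1-carbaldehyde (CHO cis to the side chain) | O=C[C@@]1(C)CCC=C(C)[C@H]1CC/C(C)=C/CCC(C)=O | intermediate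
7 | (5E)-8-[(1R,6S)-6-(hydroxymethyl)-2,6-dimethylcyclohex-2-en-1-yl]-6-methyloct-5-en-2-one | OC[C@@]1(C)CCC=C(C)[C@H]1CC/C(C)=C/CCC(C)=O | intermediate
8 | [(1S,2R)-1,3-dimethyl-2-[(3E)-3-methyl-7-oxooct-3-en-1-yl]cyclohex-3-en-1-yl]methyl 2,2-dimethylpropanoate | CC(C)(C)C(=O)OC[C@@]1(C)CCC=C(C)[C@H]1CC/C(C)=C/CCC(C)=O | intermediate
9 | 8α,13-epoxy-19-pivaloyloxy-14,15-dinorlabd-12-ene (tricyclic enol ether, trans-fused) | CC1=CC[C@@H]2[C@@]3(C)CCC[C@](C)(COC(=O)C(C)(C)C)[C@@H]3CC[C@@]2(C)O1 | intermediate (not isolated)
10 | 8α-hydroxy-19-pivaloyloxy-14,15-dinorlabdan-13-one (5α-H, 9α-H, 10β-methyl, 4β-CH2OPiv) | CC(=O)CC[C@@H]1[C@@]2(C)CCC[C@](C)(COC(=O)C(C)(C)C)[C@@H]2CC[C@@]1(C)O | intermediate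
11 | 19-pivaloyloxy-8α-(trimethylsilyloxy)-14,15-dinorlabdan-13-one | CC(=O)CC[C@@H]1[C@@]2(C)CCC[C@](C)(COC(=O)C(C)(C)C)[C@@H]2CC[C@@]1(C)O[Si](C)(C)C | intermediate
12 | lithium 13(16)-enolate of 11 | [Li]OC(=C)CC[C@@H]1[C@@]2(C)CCC[C@](C)(COC(=O)C(C)(C)C)[C@@H]2CC[C@@]1(C)O[Si](C)(C)C | intermediate (not isolated)
13 | 19-pivaloyloxy-8α-(trimethylsilyloxy)-14,15-dinorlabd-13(16)-en-13-yl trifluoromethanesulfonate | C=C(OS(=O)(=O)C(F)(F)F)CC[C@@H]1[C@@]2(C)CCC[C@](C)(COC(=O)C(C)(C)C)[C@@H]2CC[C@@]1(C)O[Si](C)(C)C | intermediate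
14 | 19-pivaloyloxy-8α-(trimethylsilyloxy)labda-13(16),14-diene | C=CC(=C)CC[C@@H]1[C@@]2(C)CCC[C@](C)(COC(=O)C(C)(C)C)[C@@H]2CC[C@@]1(C)O[Si](C)(C)C | intermediate
15 | 8α-(trimethylsilyloxy)labda-13(16),14-dien-19-ol | C=CC(=C)CC[C@@H]1[C@@]2(C)CCC[C@](C)(CO)[C@@H]2CC[C@@]1(C)O[Si](C)(C)C | intermediate (not isolated)
16 | labda-13(16),14-diene-8α,19-diol | C=CC(=C)CC[C@@H]1[C@@]2(C)CCC[C@](C)(CO)[C@@H]2CC[C@@]1(C)O | intermediate
17 | Meldrum's acid, 2,2-dimethyl-1,3-dioxane-4,6-dione | CC1(C)OC(=O)CC(=O)O1 | starting material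
18 | vanillin, 4-hydroxy-3-methoxybenzaldehyde | COc1cc(C=O)ccc1O | starting material
19 | 8α-hydroxylabda-13(16),14-dien-19-yl hydrogen malonate | C=CC(=C)CC[C@@H]1[C@@]2(C)CCC[C@](C)(COC(=O)CC(=O)O)[C@@H]2CC[C@@]1(C)O | intermediate (not isolated)
20 | 8α-hydroxylabda-13(16),14-dien-19-yl hydrogen (4-hydroxy-3-methoxybenzylidene)malonate (olefin geometry not defined) | C=CC(=C)CC[C@@H]1[C@@]2(C)CCC[C@](C)(COC(=O)C(C(=O)O)=Cc3ccc(O)c(OC)c3)[C@@H]2CC[C@@]1(C)O | intermediate (not isolated)
21 | 8α-hydroxylabda-13(16),14-dien-19-yl (E)-ferulate, (4S,5R,8R,9R,10S); [(1S,4aS,5R,6R,8aR)-6-hydroxy-1,4a,6-trimethyl-5-(3-methylidenepent-4-en-1-yl)decahydronaphthalen-1-yl]methyl (2E)-3-(4-hydroxy-3-methoxyphenyl)prop-2-enoate | C=CC(=C)CC[C@@H]1[C@@]2(C)CCC[C@](C)(COC(=O)/C=C/c3ccc(O)c(OC)c3)[C@@H]2CC[C@@]1(C)O | target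

**Count.** Total steps: 11. Longest linear sequence: 11 steps (from 1).

**Steps most likely to fail**

Step 6. The protonated ketone may capture the C8 cation too slowly, so that proton loss and unselective re-closure erode the trans C8–O/C9 relationship, or the chain olefin may be protonated in competition with the ring olefin. The fallback changes the terminating group to a carboxylic acid; it sets out from 8 and comes back at 10. The kinetic enolate of 8 (lithium diisopropylamide, −78 °C) would be hydroxylated with 2-(phenylsulfonyl)-3-phenyloxaziridine to hydroxymethyl ketone F1. NaIO4 in aqueous THF would cleave F1 to the (4E)-heptenoic acid F2. ClSO3H in 2-nitropropane at −78 °C would then close ring B with lactonisation, the well-precedented acid-terminated mode, to the trans-fused δ-lactone F3. One equivalent of MeLi in THF at −78 °C would open F3 to the methyl ketone 10.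

Step 3. Facial discrimination may be poor because the basic ketone of 4 competes with methacrolein for the boron centre and an uncatalysed background reaction intervenes; bonding at the substituted diene terminus would also lower the ortho preference. The fallback replaces catalyst control by resolution; it sets out from 4 and 5 and comes back at 7. Me2AlCl-promoted cycloaddition in CH2Cl2 at −78 °C would give the racemic endo adduct (6 together with its mirror image F4). NaBH(OAc)3 would give the racemic alcohol (7 together with F5). Esterification with (1S)-camphanic chloride and pyridine would give the diastereomeric camphanates F6 (from 7) and F7 (from F5), to be separated by crystallisation or chromatography, which should also remove any regioisomer. K2CO3 in methanol would release 7 from F6.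

Step 8. Deprotonation at the C12 methylene, or proton transfer between enolate and ketone, would give the internal enol triflate and then the wrong diene. The fallback avoids enolate regiochemistry altogether; it sets out from 10 and comes back at 16. Haloform cleavage of 10 (NaOBr from Br2 and NaOH, dioxane–water, 0 °C) followed by acidification would give the same δ-lactone F3. Diisobutylaluminium hydride at −78 °C would reduce the lactone to lactol F8 and remove the pivalate. Seyferth–Gilbert homologation with dimethyl (1-diazo-2-oxopropyl)phosphonate and K2CO3 in methanol would give the terminal alkyne F9. Ene–yne cross-metathesis with ethylene, using the second-generation Grubbs catalyst (H2IMes)(PCy3)Cl2Ru=CHPh in CH2Cl2 at 40 °C, would give diol 16 directly with no protecting group on the C8 hydroxyl.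

**Further compounds**
F1 | step 6 | [(1S,2R)-2-[(3E)-8-hydroxy-3-methyl-7-oxooct-3-en-1-yl]-1,3-dimethylcyclohex-3-en-1-yl]methyl 2,2-dimethylpropanoate | CC(C)(C)C(=O)OC[C@@]1(C)CCC=C(C)[C@H]1CC/C(C)=C/CCC(=O)CO
F2 | step 6 | (4E)-7-[(1R,6S)-2,6-dimethyl-6-(pivaloyloxymethyl)cyclohex-2-en-1-yl]-5-methylhept-4-enoic acid | CC(C)(C)C(=O)OC[C@@]1(C)CCC=C(C)[C@H]1CC/C(C)=C/CCC(=O)O
F3 | step 6 | 19-pivaloyloxy-14,15,16-trinorlabdan-13,8α-olide | O=C1CC[C@@H]2[C@@]3(C)CCC[C@](C)(COC(=O)C(C)(C)C)[C@@H]3CC[C@@]2(C)O1
F4 | step 3 | (1R,2S)-1,3-dimethyl-2-[(3E)-3-methyl-7-oxooct-3-en-1-yl]cyclohex-3-ene-1-carbaldehyde (mirror image of 6) | O=C[C@]1(C)CCC=C(C)[C@@H]1CC/C(C)=C/CCC(C)=O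
F5 | step 3 | (5E)-8-[(1S,6R)-6-(hydroxymethyl)-2,6-dimethylcyclohex-2-en-1-yl]-6-methyloct-5-en-2-one (mirror image of 7) | OC[C@]1(C)CCC=C(C)[C@@H]1CC/C(C)=C/CCC(C)=O
F6 | step 3 | (1S)-camphanate ester of 7 | O=C(OC[C@@]1(C)CCC=C(C)[C@H]1CC/C(C)=C/CCC(C)=O)[C@@]12CC[C@@](C)(C(=O)O1)C2(C)C
F7 | step 3 | (1S)-camphanate ester of F5 | O=C(OC[C@]1(C)CCC=C(C)[C@@H]1CC/C(C)=C/CCC(C)=O)[C@@]12CC[C@@](C)(C(=O)O1)C2(C)C
F8 | step 8 | 8α,13-epoxy-14,15,16-trinorlabdane-13,19-diol (lactol, anomeric centre not defined) | OC1CC[C@@H]2[C@@]3(C)CCC[C@](C)(CO)[C@@H]3CC[C@@]2(C)O1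
F9 | step 8 | 14,15-dinorlabd-13(16)-yne-8α,19-diol | C#CCC[C@@H]1[C@@]2(C)CCC[C@](C)(CO)[C@@H]2CC[C@@]1(C)O
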